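**Strategy.** Ring C is disconnected across the C8a–C4a edge of ring A. The O1–C2–C3–C4 unit, carrying the preset (S)-carbinol C2, is delivered as an enantiopure β-hydroxy Weinreb amide, and ring A as an aryne. In one operation the alkoxide O1 adds to C8a and the resulting C4a carbanion acylates C4, closing the pyranone. The aryne precursor is a silyl triflate in which a removable chlorine at C5 polarises the aryne, and O7 and the side-chain oxygen on C8 are tied as a seven-membered methylene acetal. The feature exploited is the ortho O1/C4-acyl pattern on C8a/C4a of ring A.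

Key step: step 14

Remark: flavanone numbering is used for positions (O1, C2–C4, C4a, C5–C8, C8a; side chain on C8 = C1″–C4″); the target is read as (2S,2″R); the stereochemical sense of steps 4 and 7 is assigned by analogy with acetophenone and with trisubstituted olefins, and the five building blocks marked as starting materials are taken as purchased.

**Step 1**
Reactants: 1 methyl 3,5-dibromo-4-hydroxybenzoate
Product: 2 methyl 3,5-dibromo-4-(methoxymethoxy)benzoate
Conditions: MOMCl, i-Pr2NEt, CH2Cl2, 0 °C to rt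
Reagents that add atoms: chloromethyl methyl ether (MOMCl), COCCl
Why: O-alkylation of the acidic 2,6-dibromophenol masks it as an acetal that should survive the tin, lithium amide and fluoride steps.

**Step 2**
Reactants: 2 methyl 3,5-dibromo-4-(methoxymethoxy)benzoate; 3 tributyl(3-methylbut-2-en-1-yl)stannane
Product: 4 methyl 4-(methoxymethoxy)-3,5-bis(3-methylbut-2-en-1-yl)benzoate
Conditions: Pd(PPh3)4 (8 mol %), LiCl, DMF, 100 °C
Reagents that add atoms: none
Why: Twofold Stille coupling, in which zerovalent palladium inserts into each C–Br bond and the allyl group is transferred from tin through a π-allyl complex with reductive elimination at the unsubstituted terminus, should give the linear prenyl groups.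

**Step 3**
Reactants: 4 methyl 4-(methoxymethoxy)-3,5-bis(3-methylbut-2-en-1-yl)benzoate; 5 N-methoxy-N-methylacetamide
Product: 7 N-methoxy-3-[4-(methoxymethoxy)-3,5-bis(3-methylbut-2-en-1-yl)phenyl]-N-methyl-3-oxopropanamide, via lithium amide enolate 6 (not isolated)
Conditions: LiN(i-Pr)2 (2.5 equiv), THF, –78 °C; then ester 4, –78 to 0 °C; aq NH4Cl
Reagents that add atoms: none
Why: Crossed Claisen condensation, in which the amide enolate adds to the benzoate and expels methoxide while the acidic β-keto amide stays deprotonated until the quench, should stop at the mono-acylation stage.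

**Step 4**
Reactants: 7 N-methoxy-3-[4-(methoxymethoxy)-3,5-bis(3-methylbut-2-en-1-yl)phenyl]-N-methyl-3-oxopropanamide
Product: 8 (3S)-3-hydroxy-N-methoxy-3-[4-(methoxymethoxy)-3,5-bis(3-methylbut-2-en-1-yl)phenyl]-N-methylpropanamide
Conditions: RuCl[(S,S)-TsDPEN](p-cymene) (1 mol %), HCO2H/Et3N (5:2), DMF, 40 °C
Reagents that add atoms: none
Why: Noyori–Ikariya asymmetric transfer hydrogenation, in which the (S,S)-diamine ruthenium hydride attacks the aryl ketone face fixed by the CH–π contact with the aryl ring (the acetophenone sense), should set the carbinol as (S) and leave the isolated olefins and the acetal untouched.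

**Step 5**
Reactants: 9 4-{[tert-butyl(dimethyl)silyl]oxy}phenol
Product: 10 tert-butyl[4-(methoxymethoxy)phenoxy]dimethylsilane
Conditions: MOMCl, i-Pr2NEt, CH2Cl2, 0 °C to rt
Reagents that add atoms: chloromethyl methyl ether (MOMCl), COCCl
Why: O-alkylation of the free phenol installs the chelating acetal that directs the metalation of step 6 and later becomes the cyclic acetal.

**Step 6**
Reactants: 10 tert-butyl[4-(methoxymethoxy)phenoxy]dimethylsilane; 11 1-bromo-3-methylbut-2-ene
Product: 13 tert-butyl[4-(methoxymethoxy)-3-(3-methylbut-2-en-1-yl)phenoxy]dimethylsilane, via ortho-lithiated aryl ether 12 (not isolated)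
Conditions: n-BuLi, TMEDA, THF, 0 °C; CuBr·SMe2 (10 mol %), then bromide 11, –78 °C to rt
Reagents that add atoms: none
Why: Directed ortho-metalation next to the methoxymethoxy group (the bulky silyl ether does not direct) followed by copper-catalysed SN2 allylation should place the prenyl group on the carbon that becomes C8.

**Step 7**
Reactants: 13 tert-butyl[4-(methoxymethoxy)-3-(3-methylbut-2-en-1-yl)phenoxy]dimethylsilane
Product: 14 tert-butyl(3-{[(2R)-3,3-dimethyloxiran-2-yl]methyl}-4-(methoxymethoxy)phenoxy)dimethylsilane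
Conditions: D-fructose-derived diacetonide ketone (30 mol %), Oxone (2KHSO5·KHSO4·K2SO4), K2CO3, Bu4NHSO4, MeCN/dimethoxymethane/aq Na2B4O7 buffer, 0 °C
Reagents that add atoms: potassium peroxymonosulfate KHSO5, [K+].[O-]S(=O)(=O)OO
Why: Shi asymmetric epoxidation, in which the chiral dioxirane transfers oxygen to one face of the trisubstituted olefin through a spiro transition state, should give the (R)-epoxide.

**Step 8**
Reactants: 14 tert-butyl(3-{[(2R)-3,3-dimethyloxiran-2-yl]methyl}-4-(methoxymethoxy)phenoxy)dimethylsilane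
Product: 15 (2R)-1-[5-{[tert-butyl(dimethyl)silyl]oxy}-2-(methoxymethoxy)phenyl]-3-methylbut-3-en-2-ol
Conditions: lithium 2,2,6,6-tetramethylpiperidide (from the amine and n-BuLi), Et2AlCl, toluene, 0 °C; then epoxide 14, 0 °C
Reagents that add atoms: none
Why: Aluminium-amide-mediated isomerisation of a trisubstituted epoxide to an allylic alcohol, in which the hindered amide removes a methyl proton syn to the breaking tertiary C–O bond, leaves the secondary C–O bond intact and so retains (R).

**Step 9**
Reactants: 15 (2R)-1-[5-{[tert-butyl(dimethyl)silyl]oxy}-2-(methoxymethoxy)phenyl]-3-methylbut-3-en-2-ol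
Product: 16 tert-butyldimethyl{[(4R)-4-(prop-1-en-2-yl)-4,5-dihydro-2H-1,3-benzodioxepin-7-yl]oxy}silane
Conditions: camphor-10-sulfonic acid (10 mol %), 5 Å molecular sieves, CH2Cl2 (0.01 M), 40 °C
Reagents that add atoms: none
Why: Acid-catalysed intramolecular transacetalisation, in which loss of methanol from the aryl methoxymethyl ether gives an oxocarbenium ion that the neighbouring secondary hydroxyl captures in a 7-membered ring, is driven by uptake of methanol on the sieves and does not break the carbinol C–O bond.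

**Step 10**
Reactants: 16 tert-butyldimethyl{[(4R)-4-(prop-1-en-2-yl)-4,5-dihydro-2H-1,3-benzodioxepin-7-yl]oxy}silane
Product: 17 (4R)-4-(prop-1-en-2-yl)-4,5-dihydro-2H-1,3-benzodioxepin-7-ol
Conditions: Bu4NF, THF, 0 °C; aq NH4Cl
Reagents that add atoms: none
Why: Fluoride cleaves the aryl silyl ether through a pentacoordinate silicate while the cyclic acetal and the olefin are inert.

**Step 11**
Reactants: 17 (4R)-4-(prop-1-en-2-yl)-4,5-dihydro-2H-1,3-benzodioxepin-7-ol
Product: 18 (4R)-8-chloro-4-(prop-1-en-2-yl)-4,5-dihydro-2H-1,3-benzodioxepin-7-ol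
Conditions: N-chlorosuccinimide (1.0 equiv), i-Pr2NH (10 mol %), CH2Cl2, 0 °C
Reagents that add atoms: N-chlorosuccinimide, O=C1CCC(=O)N1Cl
Why: Electrophilic chlorination ortho to the free phenol (para is blocked by the ring oxygen) should favour the ortho carbon remote from the benzylic CH2, which is the future flavanone C5.

**Step 12**
Reactants: 18 (4R)-8-chloro-4-(prop-1-en-2-yl)-4,5-dihydro-2H-1,3-benzodioxepin-7-ol
Product: 19 (4R)-6-bromo-8-chloro-4-(prop-1-en-2-yl)-4,5-dihydro-2H-1,3-benzodioxepin-7-ol
Conditions: N-bromosuccinimide (1.05 equiv), CH2Cl2, –20 to 0 °C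
Reagents that add atoms: N-bromosuccinimide, O=C1CCC(=O)N1Br
Why: Electrophilic bromination should go to the only remaining position ortho to the phenol, the future flavanone C8a.

**Step 13**
Reactants: 19 (4R)-6-bromo-8-chloro-4-(prop-1-en-2-yl)-4,5-dihydro-2H-1,3-benzodioxepin-7-ol
Product: 23 (4R)-8-chloro-4-(prop-1-en-2-yl)-6-(trimethylsilyl)-4,5-dihydro-2H-1,3-benzodioxepin-7-yl trifluoromethanesulfonate, via trimethylsilyl ether 20 (not isolated), via aryllithium 21 (not isolated), via lithium 2-silylphenoxide 22 (not isolated)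
Conditions: HN(SiMe3)2, THF, 65 °C, concentrate; n-BuLi, THF, –78 °C; Tf2O, –78 °C
Reagents that add atoms: hexamethyldisilazane, C[Si](C)(C)N[Si](C)(C)C; trifluoromethanesulfonic anhydride, O=S(=O)(OS(=O)(=O)C(F)(F)F)C(F)(F)F
Why: One-pot O-silylation, bromine–lithium exchange (the aryl chloride does not exchange at –78 °C), retro-Brook shift of silicon from oxygen to the lithiated carbon and O-triflation of the phenoxide is the standard entry to ortho-silylaryl triflates.

**Step 14**
Reactants: 8 (3S)-3-hydroxy-N-methoxy-3-[4-(methoxymethoxy)-3,5-bis(3-methylbut-2-en-1-yl)phenyl]-N-methylpropanamide; 23 (4R)-8-chloro-4-(prop-1-en-2-yl)-6-(trimethylsilyl)-4,5-dihydro-2H-1,3-benzodioxepin-7-yl trifluoromethanesulfonate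
Product: 28 (2S)-5-chloro-2-[4-(methoxymethoxy)-3,5-bis(3-methylbut-2-en-1-yl)phenyl]chroman-4-one whose O7 and C8 are bridged by O–CH2–O–CH(isopropenyl)–CH2 with (R) at the bridging CH, via sodium alkoxide 24 (not isolated), via 3-chloroaryne 25 (not isolated), via aryl anion adduct 26 (not isolated), via tetrahedral hemiaminal salt 27 (not isolated)
Conditions: NaH (1.05 equiv), THF, 0 °C; then silyl triflate (1.4 equiv), CsF (3 equiv), 18-crown-6, THF, 0 °C to rt; aq NH4Cl, 0 °C
Reagents that add atoms: none
Why: Proposed new method: fluoride attack on silicon expels triflate to give the 3-chloroaryne 25, the sodium alkoxide 24 adds through O1 to C8a, and the C4a carbanion of 26 adds to the Weinreb carbonyl to give the chelated tetrahedral salt 27, which releases the ketone only on the ammonium chloride quench. The closest known reaction types are the fluoride-mediated annulation of arynes with salicylate esters to xanthones (oxygen addition, then intramolecular acyl capture) and the insertion of arynes into the N–C(O) bond of β-lactams; here the nucleophile is an aliphatic alkoxide and the acyl acceptor an amide. Ring C closes by 6-exo-trig attack of the aryl anion on C4. No stereocentre is formed: C2 stays (S) because its C–O bond is never broken and the ketone appears only under the neutral quench, so retro-oxa-Michael opening cannot scramble it. The step needs oxygen attack at C8a and not at C4a; the chlorine on C5 distorts the aryne so that C8a is the more linear and more electrophilic carbon and the developing charge at C4a sits next to the inductive acceptor. The methylene acetal holds the side-chain oxygen where it cannot reach C8a, and the isopropenyl group has no allylic hydrogen placed for an intramolecular ene reaction.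

**Step 15**
Reactants: 28 the 5-chloro flavanone of step 14
Product: 29 (2S)-2-[4-(methoxymethoxy)-3,5-bis(3-methylbut-2-en-1-yl)phenyl]chroman-4-one with the same (R)-configured O7–CH2–O–CH(isopropenyl)–CH2–C8 bridge and hydrogen at C5
Conditions: Pd(OAc)2 (5 mol %), XPhos (10 mol %), HCO2H (3 equiv), Et3N (4 equiv), DMF, 80 °C
Reagents that add atoms: none
Why: Palladium-catalysed transfer hydrodehalogenation (oxidative addition of the ketone-activated aryl chloride to the biarylphosphine zerovalent palladium complex, chloride–formate exchange, decarboxylation, C–H reductive elimination) should remove the directing chlorine, and the formate buffer is too weakly basic to enolise the flavanone.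

**Step 16**
Reactants: 29 the dechlorinated protected flavanone of step 15
Product: 30 (2S)-7-hydroxy-2-[4-hydroxy-3,5-bis(3-methylbut-2-en-1-yl)phenyl]-8-[(2R)-2-hydroxy-3-methylbut-3-en-1-yl]chroman-4-one (target)
Conditions: ZnBr2 (2 equiv), n-PrSH (6 equiv), CH2Cl2, 0 °C to rt
Reagents that add atoms: none
Why: Lewis acid–thiol cleavage of formaldehyde acetals, in which zinc bromide activates the acetal oxygens and the thiol takes up each CH2 unit as the dithioacetal, should free the B-ring phenol and open the dioxepine to the C7 phenol and the (R)-carbinol without touching either stereocentre.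

**Compound list**

1 | methyl 3,5-dibromo-4-hydroxybenzoate | COC(=O)c1cc(Br)c(O)c(Br)c1 | starting material
2 | methyl 3,5-dibromo-4-(methoxymethoxy)benzoate | COCOc1c(Br)cc(C(=O)OC)cc1Br | intermediate
3 | tributyl(3-methylbut-2-en-1-yl)stannane | CCCC[Sn](CCCC)(CCCC)CC=C(C)C | starting material
4 | methyl 4-(methoxymethoxy)-3,5-bis(3-methylbut-2-en-1-yl)benzoate | COCOc1c(CC=C(C)C)cc(C(=O)OC)cc1CC=C(C)C | intermediate
5 | N-methoxy-N-methylacetamide | CON(C)C(C)=O | starting material
6 | lithium enolate of N-methoxy-N-methylacetamide | C=C([O-])N(C)OC.[Li+] | intermediate (not isolated)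
7 | N-methoxy-3-[4-(methoxymethoxy)-3,5-bis(3-methylbut-2-en-1-yl)phenyl]-N-methyl-3-oxopropanamide | COCOc1c(CC=C(C)C)cc(C(=O)CC(=O)N(C)OC)cc1CC=C(C)C | intermediate
8 | (3S)-3-hydroxy-N-methoxy-3-[4-(methoxymethoxy)-3,5-bis(3-methylbut-2-en-1-yl)phenyl]-N-methylpropanamide | CON(C)C(=O)C[C@H](O)c1cc(CC=C(C)C)c(OCOC)c(CC=C(C)C)c1 | intermediate
9 | 4-{[tert-butyl(dimethyl)silyl]oxy}phenol | CC(C)(C)[Si](C)(C)Oc1ccc(O)cc1 | starting material
10 | tert-butyl[4-(methoxymethoxy)phenoxy]dimethylsilane | COCOc1ccc(O[Si](C)(C)C(C)(C)C)cc1 | intermediate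
11 | 1-bromo-3-methylbut-2-ene | CC(C)=CCBr | starting material
12 | [5-{[tert-butyl(dimethyl)silyl]oxy}-2-(methoxymethoxy)phenyl]lithium | COCOc1ccc(O[Si](C)(C)C(C)(C)C)cc1[Li] | intermediate (not isolated)
13 | tert-butyl[4-(methoxymethoxy)-3-(3-methylbut-2-en-1-yl)phenoxy]dimethylsilane | COCOc1ccc(O[Si](C)(C)C(C)(C)C)cc1CC=C(C)C | intermediate
14 | tert-butyl(3-{[(2R)-3,3-dimethyloxiran-2-yl]methyl}-4-(methoxymethoxy)phenoxy)dimethylsilane | COCOc1ccc(O[Si](C)(C)C(C)(C)C)cc1C[C@H]1OC1(C)C | intermediate
15 | (2R)-1-[5-{[tert-butyl(dimethyl)silyl]oxy}-2-(methoxymethoxy)phenyl]-3-methylbut-3-en-2-ol | C=C(C)[C@H](O)Cc1cc(O[Si](C)(C)C(C)(C)C)ccc1OCOC | intermediate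
16 | tert-butyldimethyl{[(4R)-4-(prop-1-en-2-yl)-4,5-dihydro-2H-1,3-benzodioxepin-7-yl]oxy}silane | C=C(C)[C@H]1Cc2cc(O[Si](C)(C)C(C)(C)C)ccc2OCO1 | intermediate
17 | (4R)-4-(prop-1-en-2-yl)-4,5-dihydro-2H-1,3-benzodioxepin-7-ol | C=C(C)[C@H]1Cc2cc(O)ccc2OCO1 | intermediate
18 | (4R)-8-chloro-4-(prop-1-en-2-yl)-4,5-dihydro-2H-1,3-benzodioxepin-7-ol | C=C(C)[C@H]1Cc2cc(O)c(Cl)cc2OCO1 | intermediate
19 | (4R)-6-bromo-8-chloro-4-(prop-1-en-2-yl)-4,5-dihydro-2H-1,3-benzodioxepin-7-ol | C=C(C)[C@H]1Cc2c(Br)c(O)c(Cl)cc2OCO1 | intermediate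
20 | trimethylsilyl ether of 19 | C=C(C)[C@H]1Cc2c(Br)c(O[Si](C)(C)C)c(Cl)cc2OCO1 | intermediate (not isolated)
21 | 6-lithio analogue of 20 (lithium in place of bromine) | C=C(C)[C@H]1Cc2c([Li])c(O[Si](C)(C)C)c(Cl)cc2OCO1 | intermediate (not isolated)
22 | lithium (4R)-8-chloro-4-(prop-1-en-2-yl)-6-(trimethylsilyl)-4,5-dihydro-2H-1,3-benzodioxepin-7-olate | C=C(C)[C@H]1Cc2c([Si](C)(C)C)c([O-])c(Cl)cc2OCO1.[Li+] | intermediate (not isolated)
23 | (4R)-8-chloro-4-(prop-1-en-2-yl)-6-(trimethylsilyl)-4,5-dihydro-2H-1,3-benzodioxepin-7-yl trifluoromethanesulfonate | C=C(C)[C@H]1Cc2c([Si](C)(C)C)c(OS(=O)(=O)C(F)(F)F)c(Cl)cc2OCO1 | intermediate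
24 | sodium alkoxide of 8 | CON(C)C(=O)C[C@H]([O-])c1cc(CC=C(C)C)c(OCOC)c(CC=C(C)C)c1.[Na+] | intermediate (not isolated)
25 | (4R)-8-chloro-6,7-didehydro-4-(prop-1-en-2-yl)-4,5-dihydro-2H-1,3-benzodioxepine (aryne) | C=C(C)[C@H]1CC2=C(OCO1)C=C(Cl)C#C2 | intermediate (not isolated)
26 | sodium aryl anion formed by addition of 24 through oxygen to C8a of 25 (charge at C4a) | C=C(C)[C@H]1Cc2c(OCO1)cc(Cl)[c-]c2O[C@H](c3cc(CC=C(C)C)c(OCOC)c(CC=C(C)C)c3)CC(=O)N(C)OC.[Na+] | intermediate (not isolated)
27 | sodium salt of the C4 hemiaminal (C4 bears O– and N(OMe)Me) of 28 | C=C(C)[C@H]1Cc2c(OCO1)cc(Cl)c3c2O[C@H](c4cc(CC=C(C)C)c(OCOC)c(CC=C(C)C)c4)CC3([O-])N(C)OC.[Na+] | intermediate (not isolated)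
28 | (2S)-5-chloro-2-[4-(methoxymethoxy)-3,5-bis(3-methylbut-2-en-1-yl)phenyl]chroman-4-one with the (R)-configured O7–CH2–O–CH(isopropenyl)–CH2–C8 bridge | C=C(C)[C@H]1Cc2c(OCO1)cc(Cl)c3c2O[C@H](c4cc(CC=C(C)C)c(OCOC)c(CC=C(C)C)c4)CC3=O | intermediate
29 | 5-dechloro analogue of 28 | C=C(C)[C@H]1Cc2c(OCO1)ccc3c2O[C@H](c4cc(CC=C(C)C)c(OCOC)c(CC=C(C)C)c4)CC3=O | intermediate
30 | (2S)-7-hydroxy-2-[4-hydroxy-3,5-bis(3-methylbut-2-en-1-yl)phenyl]-8-[(2R)-2-hydroxy-3-methylbut-3-en-1-yl]chroman-4-one | C=C(C)[C@H](O)Cc1c(O)ccc2c1O[C@H](c1cc(CC=C(C)C)c(O)c(CC=C(C)C)c1)CC2=O | target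

**Step count and risks**

Total step count: 16. Longest linear sequence: 12 steps (steps 5 to 16, from 9 to 30); the amide branch (steps 1 to 4) joins at step 14.

Steps most likely to fail:

1. Step 14. The C4a carbanion may be protonated before it reaches the amide, leaving an uncyclised aryl ether. The alkoxide may add to C4a instead of C8a. The ortho-chloroaryl anion may lose chloride. The hemiaminal salt may collapse early, followed by base-induced ring opening and erosion at C2.
   Fallback (known chemistry), from ester 4 and silyl triflate 23, returning at 28: LiAlH4 in THF at 0 °C should reduce 4 to [4-(methoxymethoxy)-3,5-bis(3-methylbut-2-en-1-yl)phenyl]methanol F1. Oxidation of F1 with MnO2 in CH2Cl2 should give 4-(methoxymethoxy)-3,5-bis(3-methylbut-2-en-1-yl)benzaldehyde F2. Doebner–Knoevenagel condensation of F2 with malonic acid in pyridine containing piperidine at 90 °C should give (E)-3-[4-(methoxymethoxy)-3,5-bis(3-methylbut-2-en-1-yl)phenyl]acrylic acid F3. Heating F3 with 23 and CsF in THF at 125 °C is the known insertion of arynes into the C–O bond of carboxylic acids: the carboxylate oxygen adds to C8a and the acyl group shifts to C4a. This should give (E)-1-[(4R)-8-chloro-6-hydroxy-4-(prop-1-en-2-yl)-4,5-dihydro-2H-1,3-benzodioxepin-7-yl]-3-[4-(methoxymethoxy)-3,5-bis(3-methylbut-2-en-1-yl)phenyl]prop-2-en-1-one F4, the 2′-hydroxychalcone carrying the chlorodioxepine ring. A work-up with KOH in aqueous EtOH should keep the chalcone open as its phenoxide. A cinchona-alkaloid thiourea catalyst, in the pseudo-enantiomeric form that delivers the 2S configuration, should then close ring C of F4 by enantioselective intramolecular oxa-Michael addition to give 28.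

2. Step 15. Oxidative addition into the hindered, electron-rich aryl chloride may be sluggish, and palladium hydride may migrate into the isopropenyl or prenyl double bonds.
   Fallback, from phenol 17, returning at 29: bromine replaces chlorine as the directing halogen. N-bromosuccinimide in CH2Cl2 at 0 °C should give (4R)-8-bromo-4-(prop-1-en-2-yl)-4,5-dihydro-2H-1,3-benzodioxepin-7-ol F5. N-iodosuccinimide should then convert F5 into (4R)-8-bromo-6-iodo-4-(prop-1-en-2-yl)-4,5-dihydro-2H-1,3-benzodioxepin-7-ol F6. The one-pot sequence of step 13 applied to F6, with iodine–lithium exchange selective over bromine at –78 °C, should give (4R)-8-bromo-4-(prop-1-en-2-yl)-6-(trimethylsilyl)-4,5-dihydro-2H-1,3-benzodioxepin-7-yl trifluoromethanesulfonate F7. Annulation of F7 with 8 under the conditions of step 14 should give the 5-bromo analogue of 28 F8. Radical chain reduction of F8 with Bu3SnH and azobisisobutyronitrile in toluene at 80 °C should then give 29.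

3. Step 9. The methoxymethyl group may be lost without ring closure, acetal exchange may occur between molecules, or acid may ionise the allylic carbinol.
   Fallback, from 15, returning at 16: ZnBr2 and n-PrSH in CH2Cl2 at 0 °C should remove the methoxymethyl group to give 4-{[tert-butyl(dimethyl)silyl]oxy}-2-[(2R)-2-hydroxy-3-methylbut-3-en-1-yl]phenol F9. Double Williamson alkylation of F9 with CH2Br2 and NaH in DMF at 0 °C to rt under high dilution should then close the 7-membered methylene acetal 16.

**Further compounds**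

F1 | step 14 | [4-(methoxymethoxy)-3,5-bis(3-methylbut-2-en-1-yl)phenyl]methanol | OCc1cc(CC=C(C)C)c(OCOC)c(CC=C(C)C)c1
F2 | step 14 | 4-(methoxymethoxy)-3,5-bis(3-methylbut-2-en-1-yl)benzaldehyde | O=Cc1cc(CC=C(C)C)c(OCOC)c(CC=C(C)C)c1
F3 | step 14 | (E)-3-[4-(methoxymethoxy)-3,5-bis(3-methylbut-2-en-1-yl)phenyl]acrylic acid | OC(=O)/C=C/c1cc(CC=C(C)C)c(OCOC)c(CC=C(C)C)c1
F4 | step 14 | (E)-1-[(4R)-8-chloro-6-hydroxy-4-(prop-1-en-2-yl)-4,5-dihydro-2H-1,3-benzodioxepin-7-yl]-3-[4-(methoxymethoxy)-3,5-bis(3-methylbut-2-en-1-yl)phenyl]prop-2-en-1-one | C=C(C)[C@H]1Cc2c(OCO1)cc(Cl)c(C(=O)/C=C/c3cc(CC=C(C)C)c(OCOC)c(CC=C(C)C)c3)c2O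
F5 | step 15 | (4R)-8-bromo-4-(prop-1-en-2-yl)-4,5-dihydro-2H-1,3-benzodioxepin-7-ol | C=C(C)[C@H]1Cc2cc(O)c(Br)cc2OCO1
F6 | step 15 | (4R)-8-bromo-6-iodo-4-(prop-1-en-2-yl)-4,5-dihydro-2H-1,3-benzodioxepin-7-ol | C=C(C)[C@H]1Cc2c(I)c(O)c(Br)cc2OCO1
F7 | step 15 | (4R)-8-bromo-4-(prop-1-en-2-yl)-6-(trimethylsilyl)-4,5-dihydro-2H-1,3-benzodioxepin-7-yl trifluoromethanesulfonate | C=C(C)[C@H]1Cc2c([Si](C)(C)C)c(OS(=O)(=O)C(F)(F)F)c(Br)cc2OCO1
F8 | step 15 | 5-bromo analogue of 28 | C=C(C)[C@H]1Cc2c(OCO1)cc(Br)c3c2O[C@H](c4cc(CC=C(C)C)c(OCOC)c(CC=C(C)C)c4)CC3=O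
F9 | step 9 | 4-{[tert-butyl(dimethyl)silyl]oxy}-2-[(2R)-2-hydroxy-3-methylbut-3-en-1-yl]phenol | C=C(C)[C@H](O)Cc1cc(O[Si](C)(C)C(C)(C)C)ccc1O
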